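Remark on the chemistry: 12 and 14 are drawn as Z isomers (ring B trans to the carbonyl carbon), the thermodynamically preferred geometry, which step 6 erases. The aryne maps onto ring A as aryne C1 = C8a, C2 = C4a, C3–OMe = O5 and C5–OMe = O7, which agrees with the target, so the structures of 8, 12 and 14 need no correction.

## Structural features

The target is a flavone: ring A (benzo) is fused along C4a–C8a to ring C, a 4H-pyran-4-one, and ring B, a 2,3,4-trimethoxyphenyl group, is attached to C2 by a single sp2–sp2 bond. C3 carries a methoxy group, so ring C is fully substituted, and the molecule has no stereocentre, which makes the whole problem one of substitution pattern. Ring A carries OH at C5 (hydrogen-bonded to the C4 carbonyl), H at C6, OMe at C7 and OH at C8, so two free phenols must end up among five methyl ethers. The fragile elements are the 5,8-hydroquinone, which air-oxidises to the 5,8-quinone (fastest in base), ring C, which opens in hot alkali, and the 3- and 5-methoxy groups, both within chelating distance of the C4 carbonyl and therefore exposed to Lewis acids. The real difficulty is the oxygen at C8: it sits next to C8a, so a plan that brings ring A in as one piece must either carry it through the ring-forming chemistry or add it late. The key step uses the fact that C8a (bonded to O1) and C4a (bonded to the acyl carbon C4) are neighbours in ring A with the C5 oxygen beside C4a. An aryne spanning C4a–C8a is polarised by that oxygen, so an oxygen nucleophile adds at C8a and the acyl group lands on C4a.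

## Logic of the disconnections

19 to 17: the C8–O bond is cut. C8 is para to the free 5-hydroxyl of 17, the position a persulfate oxidation of a phenolate attacks. An oxygen carried at C8 from the start would flank the aryne carbon that becomes C8a and cancel the regiocontrol of the key step. The cut reduces ring A to a symmetrical 1,3,5-trioxygenated pattern. The forward step must hydroxylate C8 and not C6, and must shield the new hydroquinone from the oxidant; the sulfate ester 18 does the latter.

17 to 16: the free 5-hydroxyl is traced back to a methyl ether (the O5–CH3 bond). This makes the oxygens at C5 and C7 alike, so ring A can come from a symmetrical precursor with no regiochemical question in its preparation. The forward step must cleave one methyl ether out of six; the peri relation of O5 to the C4 carbonyl singles it out.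

16 to 14: the O1–C2 bond is cut and two hydrogens are restored, opening ring C to an acyclic 2'-hydroxy enone. The gain is a chain in which C2, C3 and C4 are already in place. The forward step must close ring C 6-endo (through 15) and dehydrogenate without attacking the two electron-rich arenes.

14 to 12 and 8 (through 13): C4–C4a and O1–C8a are cut together. These two bonds sit on adjacent carbons of ring A, so one aryne can receive both. The cut splits the molecule into a three-carbon acid that carries ring B, C2, C3 with its methoxy group and C4, and a symmetrically substituted ring A unit. The forward step needs the oxygen at the aryne carbon remote from the flanking methoxy group, acyl transfer to carbon instead of simple O-arylation, and an untouched enone.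

8 to 6 to 2 to 1: the O–S bond of the sulfonate, the C–Si bond and the carbamate C–O bond are cut in turn. The phenol oxygen of 1 becomes the leaving group and, as its carbamate, directs metalation to the neighbouring carbon, so silicon and leaving group end up ortho to each other. The symmetry of 1 makes both ortho positions identical. The forward steps need metalation beside the carbamate and not between the two methoxy groups, and base-only handling, because the aryl–silicon bond in so electron-rich a ring is acid-labile.

12 to 9 and 10 (through 11): the C2=C3 double bond (flavone numbering) is cut by a retro-aldol condensation, and the acid is traced to its methyl ester. Both pieces are cheap, and 10 supplies C3 with its methoxy group and C4. The forward step must condense a weakly acidic alkoxy ester with a hindered aldehyde; the geometry obtained matters little.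

## Other disconnections considered

Alternative 1: The cut is C4–C4a and O1–C2, closing ring C onto an intact ring A. In the forward key step phloroglucinol A1 and the ketoester A2, ethyl 2-methoxy-3-oxo-3-(2,3,4-trimethoxyphenyl)propanoate (racemic), would be heated neat near 250 °C (Mentzer condensation). The ester carbon of A2 acylates a ring carbon of A1 and a phenol oxygen condenses with the ketone, giving the flavone A3, 5,7-dihydroxy-3-methoxy-2-(2,3,4-trimethoxyphenyl)-4H-chromen-4-one.

In its favour:
- A1 is symmetrical, so no regiochemical question arises on ring A.
- The 5-hydroxyl of A3 arrives free, so no Lewis-acid demethylation is needed; on this point the alternative is better.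
- Selective 7-O-methylation of A3 (the 5-hydroxyl is hydrogen-bonded and less acidic) would converge on 17.
- A2 should need one or two steps (Claisen acylation of a methoxyacetate enolate by a ring B aroyl donor), followed by condensation, methylation and Elbs oxidation. That is about five steps against eight, so the alternative is better in step economy.

Against it:
- The conditions are harsh for an α-alkoxy-β-ketoester such as A2, which can fragment or self-condense.
- The ketone of A2 is deactivated by an electron-rich, ortho-substituted aryl group, which slows the O1–C2 closure.
- Coumarin formation in the opposite orientation is a known competitor.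
- The partial methylation of A3 adds a selectivity problem of its own.

In comparison, this route is thermal and uncatalysed with regiochemistry fixed by symmetry; the chosen step is fluoride-triggered with regiochemistry fixed by the flanking methoxy group. Both plans end with the same C8 hydroxylation, so they are equal on the hardest structural point.

Alternative 2: The cut is C5–C4a and C8–C8a, building ring A onto a finished ring C. In the forward key step the sulfinylpyranone A4, 3-methoxy-5-(phenylsulfinyl)-2-(2,3,4-trimethoxyphenyl)-4H-pyran-4-one (racemic at sulfur), reacts through its C5=C6 bond with the diene A5, 1-(benzyloxy)-2,4-dimethoxy-4-(trimethylsilyloxy)buta-1,3-diene, in a Diels–Alder addition. The ketene-acetal carbon of A5 bonds to the sulfinyl-bearing carbon of A4 (future C4a) and the benzyloxy terminus to the carbon beside the ring oxygen (future C8a). Sulfoxide syn-elimination and loss of the ketal alkoxy and silyl groups then aromatise ring A to the flavone A6, 8-(benzyloxy)-5-hydroxy-3,7-dimethoxy-2-(2,3,4-trimethoxyphenyl)-4H-chromen-4-one. Hydrogenolysis of the benzyl ether of A6 would give 19.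

In its favour:
- All four ring A substituents, including the C8 oxygen, are set in one step with O5 and O8 differentiated.
- No persulfate oxidation or demethylation is needed, and the hydroquinone is unveiled last under reducing conditions.
- On the C8 problem the alternative is clearly better.

Against it:
- A4 (a fully substituted pyranone bearing a sulfoxide) and A5 (a hydrolytically fragile tetra-oxygenated diene) each need a multi-step preparation, so the count should exceed ten steps.
- The dienophile A4 is a tetrasubstituted vinylogous ester that reacts only because of the sulfinyl group.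

In comparison, the alternative is structurally superior. Mechanistically it is a pericyclic step with matched polarisation against a polar aryne addition. It is worse in step economy and in the handling of intermediates.

Alternative 3: The cut is C4a–C4 and C4–C3, with C4 introduced as a one-carbon unit. In the forward key step the aryl iodide A7, 2-iodo-1,5-dimethoxy-3-(methoxymethoxy)benzene, carbon monoxide A8 and the enolate of the ketone A9, 2-methoxy-1-(2,3,4-trimethoxyphenyl)ethan-1-one, couple under Pd(dba)2 (zerovalent palladium) with a bisphosphine. Oxidative addition into A7, insertion of A8 and acylation of the enolate of A9 give the diketone A10, 1-[2,4-dimethoxy-6-(methoxymethoxy)phenyl]-2-methoxy-3-(2,3,4-trimethoxyphenyl)propane-1,3-dione (racemic). Acid would remove the acetal of A10 and cyclodehydrate to 16, after which steps 7 and 8 follow.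

In its favour:
- The position of iodine in A7 fixes the regiochemistry, so no isomer is possible; this is equal to or better than electronic control on an aryne.
- Ring C closes by dehydration without an oxidant, which is better than step 6.
- The count is about seven steps (two to A7 from 1, one to A9, coupling, cyclisation, then two), equal or slightly better.

Against it:
- A7 is very electron-rich with two ortho oxygens, so oxidative addition and acyl transfer at a crowded aroylpalladium centre should be slow.
- The α-methoxy enolate of A9 chelates and is a weaker nucleophile.
- A10 is open to retro-Claisen cleavage under the basic conditions.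
- The toxic gas A8 must be handled.

In comparison, the late steps are shared, so the two plans are equal on the C8 problem. The chosen plan avoids transition metals and forms both ring A bonds in one polar step.

Key step: step 5

## Route

Step 1
Reactants: 1 3,5-dimethoxyphenol
Product: 2 3,5-dimethoxyphenyl N-isopropylcarbamate
Conditions: iPrNCO, Et3N (cat.), CH2Cl2, rt
Reagents that add atoms: isopropyl isocyanate, CC(C)N=C=O
Why: Amine-catalysed addition of the phenol O–H to the isocyanate (carbamoylation); the N–H carbamate is chosen because it directs ortho-metalation and can later be removed with mild base, which the acid-labile aryl silane requires.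

Step 2
Reactants: 2 3,5-dimethoxyphenyl N-isopropylcarbamate
Product: 6 3,5-dimethoxy-2-(trimethylsilyl)phenyl N-isopropylcarbamate, via N-silyl carbamate 3 (not isolated), via aryllithium 4 (not isolated), via bis-silyl carbamate 5 (not isolated)
Conditions: TMSOTf, TMEDA, Et2O, 0 °C to rt; n-BuLi, TMEDA, −78 °C; TMSCl, −78 °C to rt; aq. NH4Cl
Reagents that add atoms: chlorotrimethylsilane, C[Si](C)(C)Cl; trimethylsilyl trifluoromethanesulfonate, C[Si](C)(C)OS(=O)(=O)C(F)(F)F (its silicon stays in 3, 4 and 5 only); n-butyllithium, [Li]CCCC (its lithium stays in 4 only)
Why: Directed ortho-metalation: in-flask N-silylation masks the N–H, the carbamate then steers lithiation to C2, which is flanked by the carbamate and a methoxy group and is identical with C6 by symmetry, and TMSCl traps 4 at −78 °C before an anionic ortho-Fries shift can set in; the N–Si bond of 5 hydrolyses on the mildly acidic work-up while the C–Si bond stays.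

Step 3
Reactants: 6 3,5-dimethoxy-2-(trimethylsilyl)phenyl N-isopropylcarbamate
Product: 8 3,5-dimethoxy-2-(trimethylsilyl)phenyl trifluoromethanesulfonate, via 2-silylphenol 7 (not isolated)
Conditions: DBU, Et2NH, MeCN, 40 °C; then PhNTf2, rt
Reagents that add atoms: N-phenylbis(trifluoromethanesulfonimide), O=S(=O)(N(c1ccccc1)S(=O)(=O)C(F)(F)F)C(F)(F)F
Why: DBU deprotonates the carbamate N–H and E1cB fragmentation expels the phenoxide of 7 and the isocyanate, which Et2NH scavenges as a urea; the phenoxide is sulfonylated in the same flask, so the electron-rich silylphenol, prone to ipso-protodesilylation, never meets acid.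

Step 4
Reactants: 9 2,3,4-trimethoxybenzaldehyde; 10 methyl methoxyacetate
Product: 12 (Z)-2-methoxy-3-(2,3,4-trimethoxyphenyl)acrylic acid, via methyl ester 11 (not isolated)
Conditions: NaOMe, MeOH, reflux; then aq. NaOH, reflux; HCl to pH 2
Reagents that add atoms: sodium hydroxide, [Na+].[OH-]
Why: Claisen-type aldol condensation of the ester enolate with a non-enolisable aldehyde, E1cB dehydration to the conjugated ester 11 under equilibrating conditions that favour the Z isomer (aryl trans to the carbonyl carbon), then saponification in the same flask.

Step 5
Reactants: 12 (Z)-2-methoxy-3-(2,3,4-trimethoxyphenyl)acrylic acid; 8 3,5-dimethoxy-2-(trimethylsilyl)phenyl trifluoromethanesulfonate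
Product: 14 (Z)-1-(2-hydroxy-4,6-dimethoxyphenyl)-2-methoxy-3-(2,3,4-trimethoxyphenyl)prop-2-en-1-one, via 3,5-dimethoxybenzyne 13 (not isolated)
Conditions: 8 (1.5 equiv), CsF (4 equiv), THF, 125 °C, sealed tube; aq. NH4Cl
Reagents that add atoms: none
Why: Fluoride attacks silicon in 8 and the resulting aryl anion expels triflate, releasing aryne 13 slowly beside the cesium carboxylate that excess CsF makes from 12. The carboxylate oxygen adds to the aryne carbon meta to the flanking methoxy group (future C8a), because this places the developing carbanion on the carbon next to the C–OMe bond (future C4a), where the inductive pull of oxygen and the angle distortion of a 3-alkoxyaryne both favour it. The aryl anion then attacks the neighbouring ester carbonyl (4-exo-trig), and the strained benzoxetene alkoxide reopens by C–O cleavage to the ortho-acyl phenoxide, a net anionic 1,3 O-to-C acyl shift of the Fries type. The closest known reaction type is the fluoride-induced insertion of arynes into the C–O bond of carboxylic acids to give ortho-hydroxyaryl ketones, with aryne acyl-alkylation as its carbon analogue. No ring is closed in the isolated product and no stereocentre is formed; the Z alkene is a spectator and its geometry is of no later consequence. Three selectivities are needed: regiochemistry on the aryne, secured by the 3-methoxy group; acyl transfer in preference to protonation of the aryl anion (which would give the simple aryl ester), secured by the high temperature and by full conversion of the acid into its cesium salt; and carbonyl attack in preference to 6-endo conjugate attack at the β-carbon, secured by proximity and by the donor methoxy group on the acrylate. Any phenoxide that adds to the enone in the flask gives flavanone 15, which lies on the path of step 6 and is carried forward together with 14.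

Step 6
Reactants: 14 (Z)-1-(2-hydroxy-4,6-dimethoxyphenyl)-2-methoxy-3-(2,3,4-trimethoxyphenyl)prop-2-en-1-one
Product: 16 3,5,7-trimethoxy-2-(2,3,4-trimethoxyphenyl)-4H-chromen-4-one, via 3-methoxyflavanone 15 (not isolated)
Conditions: I2 (10 mol%), DMSO, 130 °C
Reagents that add atoms: none
Why: Iodine-catalysed oxidative cyclisation of a 2'-hydroxychalcone: 6-endo oxa-Michael addition gives racemic 15, iodination of its enol at C3 and loss of HI (eased by the C3 methoxy group, which stabilises the cation) give the chromone, and DMSO reoxidises HI to I2; the small iodine loading should keep iodination of ring A down, and both stereocentres of 15 are erased.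

Step 7
Reactants: 16 3,5,7-trimethoxy-2-(2,3,4-trimethoxyphenyl)-4H-chromen-4-one
Product: 17 5-hydroxy-3,7-dimethoxy-2-(2,3,4-trimethoxyphenyl)-4H-chromen-4-one
Conditions: BCl3 (1.5 equiv), CH2Cl2, −78 to 0 °C; then H2O
Reagents that add atoms: none
Why: Chelation-controlled Lewis-acid ether cleavage: BCl3 bridges the C4 carbonyl and the peri oxygen O5 in a six-membered chelate and chloride removes that methyl group by SN2; the 3-methoxy group would need a more strained five-membered chelate and the ring B ethers have no carbonyl partner, so limited reagent and low temperature should leave them intact.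

Step 8
Reactants: 17 5-hydroxy-3,7-dimethoxy-2-(2,3,4-trimethoxyphenyl)-4H-chromen-4-one
Product: 19 5,8-dihydroxy-3,7-dimethoxy-2-(2,3,4-trimethoxyphenyl)-4H-chromen-4-one (5,8-dihydroxy-3,7,2',3',4'-pentamethoxyflavone), via 8-sulfate 18 (not isolated)
Conditions: K2S2O8, aq. KOH, pyridine, 15 °C to rt; then HCl, Na2SO3 (cat.), 90 °C
Reagents that add atoms: potassium peroxydisulfate, [K+].[K+].[O-]S(=O)(=O)OOS(=O)(=O)[O-]
Why: Elbs persulfate oxidation: the phenolate of 17 attacks a peroxide oxygen through C8, the carbon para to O5 (C6 is flanked by two oxygens and the para mode is the inherent preference), giving aryl sulfate 18; this ester shields the hydroquinone from further oxidation until acid hydrolysis under sulfite releases 19.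

## Compound list

1 | 3,5-dimethoxyphenol | COc1cc(O)cc(OC)c1 | starting material
2 | 3,5-dimethoxyphenyl N-isopropylcarbamate | COc1cc(OC)cc(OC(=O)NC(C)C)c1 | intermediate
3 | 3,5-dimethoxyphenyl N-isopropyl-N-(trimethylsilyl)carbamate | COc1cc(OC)cc(OC(=O)N(C(C)C)[Si](C)(C)C)c1 | intermediate
4 | [2-{[isopropyl(trimethylsilyl)carbamoyl]oxy}-4,6-dimethoxyphenyl]lithium | COc1cc(OC)c([Li])c(OC(=O)N(C(C)C)[Si](C)(C)C)c1 | intermediate
5 | 3,5-dimethoxy-2-(trimethylsilyl)phenyl N-isopropyl-N-(trimethylsilyl)carbamate | COc1cc(OC)c([Si](C)(C)C)c(OC(=O)N(C(C)C)[Si](C)(C)C)c1 | intermediate
6 | 3,5-dimethoxy-2-(trimethylsilyl)phenyl N-isopropylcarbamate | COc1cc(OC)c([Si](C)(C)C)c(OC(=O)NC(C)C)c1 | intermediate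
7 | 3,5-dimethoxy-2-(trimethylsilyl)phenol (present as its amidinium phenoxide) | COc1cc(O)c([Si](C)(C)C)c(OC)c1 | intermediate
8 | 3,5-dimethoxy-2-(trimethylsilyl)phenyl trifluoromethanesulfonate | COc1cc(OC)c([Si](C)(C)C)c(OS(=O)(=O)C(F)(F)F)c1 | intermediate
9 | 2,3,4-trimethoxybenzaldehyde | COc1ccc(C=O)c(OC)c1OC | starting material
10 | methyl methoxyacetate | COCC(=O)OC | starting material
11 | methyl (Z)-2-methoxy-3-(2,3,4-trimethoxyphenyl)acrylate | CO/C(C(=O)OC)=C\c1ccc(OC)c(OC)c1OC | intermediate
12 | (Z)-2-methoxy-3-(2,3,4-trimethoxyphenyl)acrylic acid | CO/C(C(=O)O)=C\c1ccc(OC)c(OC)c1OC | intermediate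
13 | 3,5-dimethoxybenzyne (1,2-didehydro-3,5-dimethoxybenzene) | COC1=CC(OC)=CC#C1 | intermediate
14 | (Z)-1-(2-hydroxy-4,6-dimethoxyphenyl)-2-methoxy-3-(2,3,4-trimethoxyphenyl)prop-2-en-1-one | CO/C(C(=O)c1c(O)cc(OC)cc1OC)=C\c1ccc(OC)c(OC)c1OC | intermediate
15 | 3,5,7-trimethoxy-2-(2,3,4-trimethoxyphenyl)chroman-4-one (racemic, cis/trans at C2/C3 not controlled, both centres erased in step 6) | COC1C(=O)c2c(OC)cc(OC)cc2OC1c1ccc(OC)c(OC)c1OC | intermediate
16 | 3,5,7-trimethoxy-2-(2,3,4-trimethoxyphenyl)-4H-chromen-4-one | COc1ccc(-c2oc3cc(OC)cc(OC)c3c(=O)c2OC)c(OC)c1OC | intermediate
17 | 5-hydroxy-3,7-dimethoxy-2-(2,3,4-trimethoxyphenyl)-4H-chromen-4-one | COc1ccc(-c2oc3cc(OC)cc(O)c3c(=O)c2OC)c(OC)c1OC | intermediate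
18 | potassium 5-hydroxy-3,7-dimethoxy-4-oxo-2-(2,3,4-trimethoxyphenyl)-4H-chromen-8-yl sulfate | COc1ccc(-c2oc3c(OS(=O)(=O)[O-])c(OC)cc(O)c3c(=O)c2OC)c(OC)c1OC.[K+] | intermediate
19 | 5,8-dihydroxy-3,7-dimethoxy-2-(2,3,4-trimethoxyphenyl)-4H-chromen-4-one | COc1ccc(-c2oc3c(O)c(OC)cc(O)c3c(=O)c2OC)c(OC)c1OC | target

## Step count and risk

Total step count: 8. Longest linear sequence: 7 (steps 1, 2, 3, 5, 6, 7, 8); the acid branch adds step 4.

Least certain steps:

Step 5 (key step). The most likely failure is protonation of the aryl anion before it reaches the carbonyl, which amounts to simple O-arylation of the acid. Conjugate attack of the aryl anion at the β-carbon, addition at the wrong aryne carbon and further arylation of the product phenoxide by excess aryne are further possibilities. All of these stem from the short lifetime of the aryl anion and the several electrophilic sites within its reach.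
Fallback, setting out from 1 and returning at 14: the aryl ketone is made by electrophilic acylation and the enone by condensation, so no aryne is needed. Hoesch acylation of 1 with methoxyacetonitrile (ZnCl2, HCl, Et2O, 0 °C; then H2O, reflux) should give, after separation of the chelated ortho-hydroxy ketone from its para-hydroxy isomer, 1-(2-hydroxy-4,6-dimethoxyphenyl)-2-methoxyethan-1-one F1. The nitrile is preferred to the acid chloride because an α-alkoxy acylium ion tends to lose carbon monoxide. Claisen–Schmidt condensation of F1 with 9 (KOH, EtOH, rt; then dilute HCl) should give 14; any flavanone 15 formed alongside is consumed in step 6.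

Step 8. Persulfate hydroxylation may stall at low conversion because the chelated, acyl-deactivated phenolate is a poor nucleophile. The alkaline medium may open ring C, and the hydroquinone may be oxidised further during sulfate hydrolysis.
Fallback, setting out from 16 and returning at 19: the C8 oxygen is brought in through a halide and a boronate instead of an electrophilic oxidant. Electrophilic iodination of 16 (NIS, cat. CF3CO2H, MeCN, 0 °C) should give 8-iodo-3,5,7-trimethoxy-2-(2,3,4-trimethoxyphenyl)-4H-chromen-4-one F2; C8, para to O5 and ortho to O1 and O7, is the expected site in a 5,7-dialkoxyflavone, with C6 and C5' of ring B as competing sites. Miyaura borylation of F2 (B2pin2, PdCl2(dppf), KOAc, dioxane, 90 °C) should give 3,5,7-trimethoxy-8-(4,4,5,5-tetramethyl-1,3,2-dioxaborolan-2-yl)-2-(2,3,4-trimethoxyphenyl)-4H-chromen-4-one F3. Oxidation of the C–B bond of F3 (H2O2, NaHCO3, THF/H2O, 0 °C) should give 8-hydroxy-3,5,7-trimethoxy-2-(2,3,4-trimethoxyphenyl)-4H-chromen-4-one F4. Chelation-controlled cleavage of the 5-methyl ether of F4 (BCl3, 2.5 equiv, CH2Cl2, −78 to 0 °C; then H2O) should then give 19, so that step 7 is replaced as well.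

Step 6. Ring A may be iodinated, HI formed at 130 °C may cleave the 5-methyl ether in part, and the sequence may stop at 15 because C3 carries a single, hindered hydrogen.
Fallback, setting out from 14 and returning at 16: ring closure alone (NaOAc (cat.), EtOH, reflux) should allow 15 to be isolated, and dehydrogenation of 15 by hydride abstraction with 2,3-dichloro-5,6-dicyano-1,4-benzoquinone (dioxane, reflux) should give 16. This path uses no iodine and makes no compound outside the list, entry F0.

Step 2. Metalation may occur between the two methoxy groups instead of beside the carbamate, the carbamoyl group may migrate to carbon if the aryllithium warms, and the silyl group may be lost by ipso-protonation during work-up.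
Fallback, setting out from 1 and returning at 8: silicon is delivered from oxygen to carbon by an anionic rearrangement instead of by directed metalation. Amine-directed ortho-bromination of 1 (NBS, cat. iPr2NH, CH2Cl2, −78 to 0 °C, separation from the para isomer) should give 2-bromo-3,5-dimethoxyphenol F5. O-Silylation of F5 (HMDS, THF, reflux) should give (2-bromo-3,5-dimethoxyphenoxy)trimethylsilane F6. Bromine–lithium exchange on F6 (n-BuLi, THF, −78 °C) should trigger a retro-Brook 1,3-shift of silicon from oxygen to carbon, giving the lithium salt of 7, which Tf2O converts into 8 in the same flask.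

## Further compounds

F1 | step 5 | 1-(2-hydroxy-4,6-dimethoxyphenyl)-2-methoxyethan-1-one | COCC(=O)c1c(O)cc(OC)cc1OC
F2 | step 8 | 8-iodo-3,5,7-trimethoxy-2-(2,3,4-trimethoxyphenyl)-4H-chromen-4-one | COc1ccc(-c2oc3c(I)c(OC)cc(OC)c3c(=O)c2OC)c(OC)c1OC
F3 | step 8 | 3,5,7-trimethoxy-8-(4,4,5,5-tetramethyl-1,3,2-dioxaborolan-2-yl)-2-(2,3,4-trimethoxyphenyl)-4H-chromen-4-one | COc1ccc(-c2oc3c(B4OC(C)(C)C(C)(C)O4)c(OC)cc(OC)c3c(=O)c2OC)c(OC)c1OC
F4 | step 8 | 8-hydroxy-3,5,7-trimethoxy-2-(2,3,4-trimethoxyphenyl)-4H-chromen-4-one | COc1ccc(-c2oc3c(O)c(OC)cc(OC)c3c(=O)c2OC)c(OC)c1OC
F0 | step 6 | none | none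
F5 | step 2 | 2-bromo-3,5-dimethoxyphenol | COc1cc(O)c(Br)c(OC)c1
F6 | step 2 | (2-bromo-3,5-dimethoxyphenoxy)trimethylsilane | COc1cc(O[Si](C)(C)C)c(Br)c(OC)c1
A1 | alternative 1 | phloroglucinol | Oc1cc(O)cc(O)c1
A2 | alternative 1 | ethyl 2-methoxy-3-oxo-3-(2,3,4-trimethoxyphenyl)propanoate (racemic) | CCOC(=O)C(OC)C(=O)c1ccc(OC)c(OC)c1OC
A3 | alternative 1 | 5,7-dihydroxy-3-methoxy-2-(2,3,4-trimethoxyphenyl)-4H-chromen-4-one | COc1ccc(-c2oc3cc(O)cc(O)c3c(=O)c2OC)c(OC)c1OC
A4 | alternative 2 | 3-methoxy-5-(phenylsulfinyl)-2-(2,3,4-trimethoxyphenyl)-4H-pyran-4-one (racemic at sulfur) | COc1ccc(-c2occ(S(=O)c3ccccc3)c(=O)c2OC)c(OC)c1OC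
A5 | alternative 2 | 1-(benzyloxy)-2,4-dimethoxy-4-(trimethylsilyloxy)buta-1,3-diene (alkene geometry not defined, lost on aromatisation) | COC(=CC(OC)=COCc1ccccc1)O[Si](C)(C)C
A6 | alternative 2 | 8-(benzyloxy)-5-hydroxy-3,7-dimethoxy-2-(2,3,4-trimethoxyphenyl)-4H-chromen-4-one | COc1ccc(-c2oc3c(OCc4ccccc4)c(OC)cc(O)c3c(=O)c2OC)c(OC)c1OC
A7 | alternative 3 | 2-iodo-1,5-dimethoxy-3-(methoxymethoxy)benzene | COCOc1cc(OC)cc(OC)c1I
A8 | alternative 3 | carbon monoxide | [C-]#[O+]
A9 | alternative 3 | 2-methoxy-1-(2,3,4-trimethoxyphenyl)ethan-1-one | COCC(=O)c1ccc(OC)c(OC)c1OC
A10 | alternative 3 | 1-[2,4-dimethoxy-6-(methoxymethoxy)phenyl]-2-methoxy-3-(2,3,4-trimethoxyphenyl)propane-1,3-dione (racemic) | COCOc1cc(OC)cc(OC)c1C(=O)C(OC)C(=O)c1ccc(OC)c(OC)c1OC
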